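## Retrosynthetic overview

1. Late-stage groups: the (Z)-4-oxo-enoate comes from a 2-alkyl-3-methylfuran (singlet oxygen, then O-methylation); the C17 enal from a C8 ketone (enol triflate, Pd/CO); the C9 side chain from a C9 exo-methylene enone; the 2α,3α-diangelate from OsO4 on a C2=C3 olefin.
2. Key disconnection: ring A is cut at C1–C10 and C2–C3. C1–C2 is vinyltriphenylphosphonium bromide, C10 a tertiary radical, C3 an aldehyde (Giese addition, reduction to the ylide, intramolecular Wittig giving C2=C3).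
3. Enabling feature: in ring B the C8 carbonyl carbon is β to the quaternary, methyl-bearing C10. C10 is therefore the ring-enlarged β-keto radical of a 1-siloxybicyclo[3.1.0]hexane (cyclopentane C5–C6–C7–C8–C10 plus cyclopropane carbon C9). C10 also lies 1,4 to C3, a non-enolisable aldehyde carbon on the C4 gem-dimethyl centre, so opening the strained cyclopropane creates ring B and triggers closure of ring A.
4. Ring order: cyclopentane (2-methylcyclopentenone) → cyclopropane → ring B (ring enlargement) and ring A (Wittig) in the key step → transient furan and butenolide in the side chain.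
5. Stereocontrol: C5 by catalytic asymmetric Mukaiyama–Michael addition; C10 by anti addition to the radical; C2/C3 by α-face dihydroxylation; C9 by equilibration α to the C8 ketone.

Key step: step 4

Remark: atom labels C1–C17 are the labdane positions of the target (C1–C10 decalin, C11–C15 side chain, C17 formyl carbon); β means the face of the C10 methyl group.

## Route

Step 1
Reactants: 1 2-methylcyclopent-2-en-1-one; 2 [(1-methoxy-2-methylprop-1-en-1-yl)oxy]trimethylsilane
Product: 3 methyl 2-methyl-2-[(1R)-2-methyl-3-(trimethylsilyloxy)cyclopent-2-en-1-yl]propanoate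
Conditions: o-tolyl-oxazaborolidine·HNTf2 (20 mol %, enantiomer that gives the 1R adduct), Ph3PO (25 mol %), toluene, −20 °C; non-aqueous work-up
Reagents that add atoms: none
Why: Mukaiyama–Michael addition under chiral oxazaborolidinium catalysis should add the ketene acetal to the enone β-carbon on the face left open by the catalyst, setting C5 (1R), while silyl transfer to the enolate oxygen fixes the C8=C10 enol ether regiospecifically.

Step 2
Reactants: 3 methyl 2-methyl-2-[(1R)-2-methyl-3-(trimethylsilyloxy)cyclopent-2-en-1-yl]propanoate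
Product: 4 methyl 2-methyl-2-[(1S,2R,5R)-1-methyl-5-(trimethylsilyloxy)bicyclo[3.1.0]hexan-2-yl]propanoate
Conditions: Zn–Ag couple, CH2I2, Et2O, reflux; pyridine work-up
Reagents that add atoms: diiodomethane ICI
Why: Simmons–Smith cyclopropanation (Conia conditions) of the electron-rich silyl enol ether should give the cis-fused siloxycyclopropane with the methylene anti to the C5 substituent; both new bridgehead centres are lost again in step 4, so this selectivity is of no consequence.

Step 3
Reactants: 4 methyl 2-methyl-2-[(1S,2R,5R)-1-methyl-5-(trimethylsilyloxy)bicyclo[3.1.0]hexan-2-yl]propanoate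
Product: 5 2-methyl-2-[(1S,2R,5R)-1-methyl-5-(trimethylsilyloxy)bicyclo[3.1.0]hexan-2-yl]propanal
Conditions: DIBAL-H (1.1 equiv), CH2Cl2, −78 °C; Rochelle salt work-up
Reagents that add atoms: none
Why: Partial DIBAL-H reduction of the α-quaternary methyl ester should stop at the aldehyde because the hindered tetrahedral aluminate survives until work-up.

Step 4
Reactants: 5 2-methyl-2-[(1S,2R,5R)-1-methyl-5-(trimethylsilyloxy)bicyclo[3.1.0]hexan-2-yl]propanal; 6 vinyltriphenylphosphonium bromide
Product: 9 (4aR,8aR)-5,5,8a-trimethyl-3,4,4a,5,8,8a-hexahydronaphthalen-2(1H)-one, via tertiary C10 β-keto radical 7 (not isolated), via phosphonium ylide 8 (not isolated)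
Conditions: [Ir(dF(CF3)ppy)2(5,5′-d(CF3)bpy)]PF6 (2 mol %), 6 (2 equiv), MeCN/CH2Cl2, 0.02 M, blue LEDs (450 nm), rt, degassed
Reagents that add atoms: none
Why: Proposed new method: single-electron oxidation of the siloxycyclopropane by the excited Ir(III) catalyst gives a radical cation whose strained internal C8–C10 bond cleaves (silyl lost to bromide), the tertiary C10 radical 7 adds to the CH2 terminus of the vinylphosphonium salt, Ir(II) reduces the α-phosphonio radical to ylide 8, and 8 olefinates the C3 aldehyde intramolecularly. The closest known reactions are the electron-transfer and Fe(III)-mediated ring enlargement of bicyclo[n.1.0]alkyl silyl ethers to β-keto radicals, the photoredox radical–polar crossover olefination of alkyl radicals with vinylphosphonium salts and aldehydes, and the two-electron Schweizer annulation; merging them into one ring-forming cascade is new. Ring B closes by strain-release β-scission (one-carbon ring enlargement of the cyclopentane, C9 being the former cyclopropane CH2), and ring A closes by a 6-exo-trig attack of the ylide carbon C2 on the aldehyde, which can only give the cis C2=C3 olefin. The only new stereocentre, quaternary C10, is controlled by C5: the bulky CMe2CHO group shields one face of the planar radical, the acceptor adds anti to it, and the trans ring fusion follows after Wittig closure. The step needs cleavage of the internal rather than the external cyclopropane bond (secured by formation of a tertiary instead of a primary radical), polarity-matched trapping (nucleophilic tertiary radical, cationic acceptor in excess), and chemoselective olefination (the C3 aldehyde is non-enolisable, whereas olefination of the C8 ketone would give an anti-Bredt alkene).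

Step 5
Reactants: 9 (4aR,8aR)-5,5,8a-trimethyl-3,4,4a,5,8,8a-hexahydronaphthalen-2(1H)-one
Product: 10 (4aR,6S,7R,8aR)-6,7-dihydroxy-5,5,8a-trimethyloctahydronaphthalen-2(1H)-one
Conditions: OsO4 (2 mol %), NMO, acetone/H2O, rt
Reagents that add atoms: N-methylmorpholine N-oxide C[N+]1([O-])CCOCC1; water O
Why: Upjohn dihydroxylation of the only olefin should occur on the α face, anti to the axial C10 and C4β methyl groups, giving the cis 2α,3α-diol as known for 4,4-dimethyl-Δ2 olefins of trans-decalins and 5α-steroids.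

Step 6
Reactants: 10 (4aR,6S,7R,8aR)-6,7-dihydroxy-5,5,8a-trimethyloctahydronaphthalen-2(1H)-one; 11 angelic acid
Product: 12 (4aR,6S,7R,8aR)-5,5,8a-trimethyl-2-oxodecahydronaphthalene-6,7-diyl bis[(2Z)-2-methylbut-2-enoate]
Conditions: 11 (4 equiv), 2,4,6-trichlorobenzoyl chloride, Et3N, toluene, rt; then 10, 80 °C (no DMAP)
Reagents that add atoms: none
Why: Yamaguchi-type esterification through the mixed anhydride, run without nucleophilic catalyst, should acylate both hydroxyls (the axial, neopentyl 3α-OH on heating) without Z to E isomerisation to the tiglate.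

Step 7
Reactants: 12 (4aR,6S,7R,8aR)-5,5,8a-trimethyl-2-oxodecahydronaphthalene-6,7-diyl bis[(2Z)-2-methylbut-2-enoate]
Product: 13 2α,3α-bis(angeloyloxy)-4,4,10β-trimethyl-5α-decal-6-en-8-one
Conditions: IBX, DMSO/toluene, 70 °C
Reagents that add atoms: none
Why: IBX dehydrogenation (Nicolaou) can only proceed towards C7/C6 because C10 is quaternary, so the Δ6-8-enone should form; this blocks C7 and leaves C9 as the only enolisable position.

Step 8
Reactants: 13 2α,3α-bis(angeloyloxy)-4,4,10β-trimethyl-5α-decal-6-en-8-one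
Product: 16 2α,3α-bis(angeloyloxy)-4,4,10β-trimethyl-9-methylene-5α-decal-6-en-8-one, via C9 Mannich base 14 (not isolated), via trimethylammonium iodide 15 (not isolated)
Conditions: LDA (1.05 equiv), THF, −78 °C; Eschenmoser's salt, −78 to 0 °C; then MeI, CH2Cl2, rt; then aq. NaHCO3
Reagents that add atoms: Eschenmoser's salt C=[N+](C)C.[I-]
Why: Kinetic α′-deprotonation of the enone (as for isophorone) should give the cross-conjugated C8–C9 enolate, which undergoes Mannich reaction; quaternisation and E1cB elimination then deliver the C9 exo-methylene carbon C11.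

Step 9
Reactants: 16 2α,3α-bis(angeloyloxy)-4,4,10β-trimethyl-9-methylene-5α-decal-6-en-8-one; 17 3-methylfuran
Product: 18 2α,3α-bis(angeloyloxy)-9β-[(3-methylfuran-2-yl)methyl]-4,4,10β-trimethyl-5α-decal-6-en-8-one
Conditions: 17 (3 equiv), Sc(OTf)3 (5 mol %), CH2Cl2, −20 to 0 °C; then DBU (cat.), rt
Reagents that add atoms: none
Why: Lewis acid-catalysed Friedel–Crafts-type conjugate addition of 3-methylfuran through its more nucleophilic C2 to the unhindered exo-methylene terminus should install the side chain; C9, being α to the C8 ketone, is equilibrated to the equatorial 9β-side-chain (9α-H) epimer.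

Step 10
Reactants: 18 2α,3α-bis(angeloyloxy)-9β-[(3-methylfuran-2-yl)methyl]-4,4,10β-trimethyl-5α-decal-6-en-8-one
Product: 20 2α,3α-bis(angeloyloxy)-9β-[(3-methylfuran-2-yl)methyl]-4,4,10β-trimethyl-5α-decal-7-en-8-yl trifluoromethanesulfonate, via lithium Δ7-enolate 19 (not isolated)
Conditions: L-Selectride (1.05 equiv), THF, −78 °C; then Comins' reagent, −78 to 0 °C
Reagents that add atoms: Comins' reagent FC(F)(F)S(=O)(=O)N(c1ccc(Cl)cn1)S(=O)(=O)C(F)(F)F
Why: L-Selectride 1,4-reduction of the β-unsubstituted enone should generate the C7–C8 enolate regiospecifically, and O-triflation fixes it as the Δ7 enol triflate without touching C9.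

Step 11
Reactants: 20 2α,3α-bis(angeloyloxy)-9β-[(3-methylfuran-2-yl)methyl]-4,4,10β-trimethyl-5α-decal-7-en-8-yl trifluoromethanesulfonate
Product: 21 2α,3α-bis(angeloyloxy)-9β-[(3-methylfuran-2-yl)methyl]-4,4,10β-trimethyl-5α-decal-7-ene-8-carbaldehyde
Conditions: Pd(PPh3)4 (5 mol %), LiCl, CO (1 atm), Bu3SnH (slow addition), THF, 50 °C
Reagents that add atoms: carbon monoxide [C-]#[O+]
Why: Palladium-catalysed reductive carbonylation of the enol triflate (Stille formylation: oxidative addition, CO insertion, hydride transfer from tin) should give the C17 enal with the double bond held at C7=C8.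

Step 12
Reactants: 21 2α,3α-bis(angeloyloxy)-9β-[(3-methylfuran-2-yl)methyl]-4,4,10β-trimethyl-5α-decal-7-ene-8-carbaldehyde
Product: 23 5-hydroxy-4-methyl-5-(decalinylmethyl)furan-2(5H)-one derived from 21 (C12 epimers), via furan 2,5-endoperoxide 22 (not isolated)
Conditions: O2, rose bengal, visible light, i-Pr2NEt, CH2Cl2, −78 °C
Reagents that add atoms: oxygen O=O
Why: [4+2] addition of singlet oxygen to the electron-rich 2,3-dialkylfuran and base-induced Kornblum–DeLaMare fragmentation of the endoperoxide at its only C–H (C15) should give the γ-hydroxybutenolide, the ring tautomer of the (Z)-4-oxo-2-enoic acid (Kernan–Faulkner conditions); the enal and angelate olefins are too electron-poor to compete.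

Step 13
Reactants: 23 5-hydroxy-4-methyl-5-(decalinylmethyl)furan-2(5H)-one derived from 21
Product: 24 target CNP0141070.1
Conditions: MeI, KHCO3, DMF, 0 °C to rt, dark
Reagents that add atoms: iodomethane CI
Why: Mild base opens the hydroxybutenolide to the (Z)-keto carboxylate, and its SN2 O-alkylation should give the open-chain methyl ester with the cis geometry inherited from the ring.

## Compound list

1 | 2-methylcyclopent-2-en-1-one | CC1=CCCC1=O | starting material
2 | [(1-methoxy-2-methylprop-1-en-1-yl)oxy]trimethylsilane | COC(O[Si](C)(C)C)=C(C)C | starting material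
3 | methyl 2-methyl-2-[(1R)-2-methyl-3-(trimethylsilyloxy)cyclopent-2-en-1-yl]propanoate | COC(=O)C(C)(C)[C@@H]1CCC(O[Si](C)(C)C)=C1C | intermediate
4 | methyl 2-methyl-2-[(1S,2R,5R)-1-methyl-5-(trimethylsilyloxy)bicyclo[3.1.0]hexan-2-yl]propanoate (cyclopropane CH2 anti to the side chain) | COC(=O)C(C)(C)[C@@H]1CC[C@@]2(O[Si](C)(C)C)C[C@@]12C | intermediate
5 | 2-methyl-2-[(1S,2R,5R)-1-methyl-5-(trimethylsilyloxy)bicyclo[3.1.0]hexan-2-yl]propanal | O=CC(C)(C)[C@@H]1CC[C@@]2(O[Si](C)(C)C)C[C@@]12C | intermediate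
6 | vinyltriphenylphosphonium bromide | C=C[P+](c1ccccc1)(c1ccccc1)c1ccccc1.[Br-] | starting material
7 | (2R)-1-methyl-2-(2-methyl-1-oxopropan-2-yl)-5-oxocyclohexyl radical (C10 radical) | O=CC(C)(C)[C@@H]1CCC(=O)C[C]1C | intermediate
8 | 2-methyl-2-{(1R,2S)-2-methyl-4-oxo-2-[2-(triphenyl-λ5-phosphanylidene)ethyl]cyclohexyl}propanal (ylide chain trans to the side chain) | O=CC(C)(C)[C@@H]1CCC(=O)C[C@@]1(C)CC=P(c2ccccc2)(c2ccccc2)c2ccccc2 | intermediate
9 | (4aR,8aR)-5,5,8a-trimethyl-3,4,4a,5,8,8a-hexahydronaphthalen-2(1H)-one (trans-fused, C2=C3 olefin, C8 ketone) | C1=CC[C@]2(C)CC(=O)CC[C@H]2C1(C)C | intermediate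
10 | (4aR,6S,7R,8aR)-6,7-dihydroxy-5,5,8a-trimethyloctahydronaphthalen-2(1H)-one (2α,3α-diol) | O[C@@H]1[C@H](O)C[C@]2(C)CC(=O)CC[C@H]2C1(C)C | intermediate
11 | angelic acid, (2Z)-2-methylbut-2-enoic acid | C/C=C(/C)C(=O)O | starting material
12 | (4aR,6S,7R,8aR)-5,5,8a-trimethyl-2-oxodecahydronaphthalene-6,7-diyl bis[(2Z)-2-methylbut-2-enoate] | C/C=C(/C)C(=O)O[C@@H]1[C@H](OC(=O)/C(C)=C\C)C[C@]2(C)CC(=O)CC[C@H]2C1(C)C | intermediate
13 | 2α,3α-bis(angeloyloxy)-4,4,10β-trimethyl-5α-decal-6-en-8-one | C/C=C(/C)C(=O)O[C@@H]1[C@H](OC(=O)/C(C)=C\C)C[C@]2(C)CC(=O)C=C[C@H]2C1(C)C | intermediate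
14 | 9-(dimethylaminomethyl) Mannich base of 13 (C9 epimers) | C/C=C(/C)C(=O)O[C@@H]1[C@H](OC(=O)/C(C)=C\C)C[C@]2(C)C(CN(C)C)C(=O)C=C[C@H]2C1(C)C | intermediate
15 | trimethylammonium iodide of 14 | C/C=C(/C)C(=O)O[C@@H]1[C@H](OC(=O)/C(C)=C\C)C[C@]2(C)C(C[N+](C)(C)C)C(=O)C=C[C@H]2C1(C)C.[I-] | intermediate
16 | 2α,3α-bis(angeloyloxy)-4,4,10β-trimethyl-9-methylene-5α-decal-6-en-8-one | C/C=C(/C)C(=O)O[C@@H]1[C@H](OC(=O)/C(C)=C\C)C[C@]2(C)C(=C)C(=O)C=C[C@H]2C1(C)C | intermediate
17 | 3-methylfuran | Cc1ccoc1 | starting material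
18 | 2α,3α-bis(angeloyloxy)-9β-[(3-methylfuran-2-yl)methyl]-4,4,10β-trimethyl-5α-decal-6-en-8-one (9α-H) | C/C=C(/C)C(=O)O[C@@H]1[C@H](OC(=O)/C(C)=C\C)C[C@]2(C)[C@@H](Cc3occc3C)C(=O)C=C[C@H]2C1(C)C | intermediate
19 | lithium Δ7-enolate from 18 | C/C=C(/C)C(=O)O[C@@H]1[C@H](OC(=O)/C(C)=C\C)C[C@]2(C)[C@@H](Cc3occc3C)C([O-])=CC[C@H]2C1(C)C.[Li+] | intermediate
20 | Δ7 enol triflate: 2α,3α-bis(angeloyloxy)-9β-[(3-methylfuran-2-yl)methyl]-4,4,10β-trimethyl-5α-decal-7-en-8-yl trifluoromethanesulfonate | C/C=C(/C)C(=O)O[C@@H]1[C@H](OC(=O)/C(C)=C\C)C[C@]2(C)[C@@H](Cc3occc3C)C(OS(=O)(=O)C(F)(F)F)=CC[C@H]2C1(C)C | intermediate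
21 | 2α,3α-bis(angeloyloxy)-9β-[(3-methylfuran-2-yl)methyl]-4,4,10β-trimethyl-5α-decal-7-ene-8-carbaldehyde | C/C=C(/C)C(=O)O[C@@H]1[C@H](OC(=O)/C(C)=C\C)C[C@]2(C)[C@@H](Cc3occc3C)C(C=O)=CC[C@H]2C1(C)C | intermediate
22 | furan 2,5-endoperoxide of 21 | C/C=C(/C)C(=O)O[C@@H]1[C@H](OC(=O)/C(C)=C\C)C[C@]2(C)[C@@H](CC34OOC(C=C3C)O4)C(C=O)=CC[C@H]2C1(C)C | intermediate
23 | γ-hydroxybutenolide: 5-hydroxy-4-methyl-5-(decalinylmethyl)furan-2(5H)-one derived from 21 (C12 epimers) | C/C=C(/C)C(=O)O[C@@H]1[C@H](OC(=O)/C(C)=C\C)C[C@]2(C)[C@@H](CC3(O)OC(=O)C=C3C)C(C=O)=CC[C@H]2C1(C)C | intermediate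
24 | CNP0141070.1: methyl (2Z)-5-[2α,3α-bis(angeloyloxy)-8-formyl-4,4,10β-trimethyl-5α-decal-7-en-9β-yl]-3-methyl-4-oxopent-2-enoate | C/C=C(/C)C(=O)O[C@@H]1[C@H](OC(=O)/C(C)=C\C)C[C@]2(C)[C@@H](CC(=O)/C(C)=C\C(=O)OC)C(C=O)=CC[C@H]2C1(C)C | target

## Step count and risks

Total step count: 13. Longest linear sequence: 13 steps (fully linear from 1 and 2).

Steps most likely to fail:

1. Step 4 (proposed new method). The radical cation may undergo back electron transfer or lose silicon without ring enlargement. Bromide may be oxidised in competition. The tertiary radical may be quenched by hydrogen abstraction before it meets the phosphonium salt. The ylide may be protonated or silylated before it olefinates. Addition syn to the C5 substituent would give the cis-fused octalone. Fallback with known chemistry, from 4 back to 9: Ito–Saegusa ring enlargement of 4 (FeCl3, DMF; then NaOAc, MeOH) should give methyl 2-methyl-2-[(1R)-2-methyl-4-oxocyclohex-2-en-1-yl]propanoate F1. Hosomi–Sakurai conjugate allylation (allyltrimethylsilane, TiCl4, CH2Cl2, −78 °C, allyl anti to the C5 substituent) gives methyl 2-methyl-2-[(1R,2R)-2-methyl-4-oxo-2-(prop-2-en-1-yl)cyclohexyl]propanoate F2. LiAlH4 reduction gives 2-[(1R,2R)-4-hydroxy-2-methyl-2-(prop-2-en-1-yl)cyclohexyl]-2-methylpropan-1-ol F3. Dess–Martin oxidation gives 2-methyl-2-[(1R,2R)-2-methyl-4-oxo-2-(prop-2-en-1-yl)cyclohexyl]propanal F4. Aldehyde-selective Wittig methylenation (Ph3P=CH2, 1 equiv, −78 °C) gives (3R,4R)-3-methyl-4-(2-methylbut-3-en-2-yl)-3-(prop-2-en-1-yl)cyclohexan-1-one F5. Ring-closing metathesis (Grubbs II, CH2Cl2, 40 °C) then gives 9. In this fallback C1–C10 and C2=C3 are made in separate steps.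

2. Step 1. The α-methyl enone may bind the catalyst poorly and react slowly or with poor facial discrimination, and the silyl enol ether may hydrolyse and lose its regiochemistry. Fallback from 1 back to 3: CBS reduction of 1 gives (S)-2-methylcyclopent-2-en-1-ol F6. Acylation with isobutyryl chloride and pyridine gives (S)-2-methylcyclopent-2-en-1-yl 2-methylpropanoate F7. Ireland–Claisen rearrangement (LDA, TMSCl, THF, −78 °C to reflux) transfers chirality to give 2-methyl-2-[(1R)-2-methylcyclopent-2-en-1-yl]propanoic acid F8. Esterification with TMSCHN2 gives methyl 2-methyl-2-[(1R)-2-methylcyclopent-2-en-1-yl]propanoate F9. Hydroboration–oxidation (BH3·THF; H2O2, NaOH) gives methyl 2-[(1R)-3-hydroxy-2-methylcyclopentyl]-2-methylpropanoate F10. Dess–Martin oxidation gives methyl 2-methyl-2-[(1R)-2-methyl-3-oxocyclopentyl]propanoate F11. Thermodynamic silylation (TMSCl, NaI, Et3N, MeCN) gives 3.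

3. Step 6. Acylation may stop at the equatorial 2α-hydroxyl, acyl migration may occur, or forcing conditions may isomerise the angelate to the tiglate. Fallback from 10 back to 12: both hydroxyls are esterified with 2-[bis(2,2,2-trifluoroethoxy)phosphoryl]propanoic acid (DIC, DMAP, CH2Cl2) to give the 2α,3α-bis{2-[bis(2,2,2-trifluoroethoxy)phosphoryl]propanoate} of 10 F12. Still–Gennari olefination with acetaldehyde (KHMDS, 18-crown-6, THF, −78 °C) then builds both (Z)-2-methylbut-2-enoates on the ester to give 12.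

## Further compounds

F1 | step 4 | methyl 2-methyl-2-[(1R)-2-methyl-4-oxocyclohex-2-en-1-yl]propanoate | COC(=O)C(C)(C)[C@@H]1CCC(=O)C=C1C
F2 | step 4 | methyl 2-methyl-2-[(1R,2R)-2-methyl-4-oxo-2-(prop-2-en-1-yl)cyclohexyl]propanoate | COC(=O)C(C)(C)[C@@H]1CCC(=O)C[C@@]1(C)CC=C
F3 | step 4 | 2-[(1R,2R)-4-hydroxy-2-methyl-2-(prop-2-en-1-yl)cyclohexyl]-2-methylpropan-1-ol (carbinol epimers) | OCC(C)(C)[C@@H]1CCC(O)C[C@@]1(C)CC=C
F4 | step 4 | 2-methyl-2-[(1R,2R)-2-methyl-4-oxo-2-(prop-2-en-1-yl)cyclohexyl]propanal | O=CC(C)(C)[C@@H]1CCC(=O)C[C@@]1(C)CC=C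
F5 | step 4 | (3R,4R)-3-methyl-4-(2-methylbut-3-en-2-yl)-3-(prop-2-en-1-yl)cyclohexan-1-one | C=CC(C)(C)[C@@H]1CCC(=O)C[C@@]1(C)CC=C
F6 | step 1 | (S)-2-methylcyclopent-2-en-1-ol | O[C@H]1CCC=C1C
F7 | step 1 | (S)-2-methylcyclopent-2-en-1-yl 2-methylpropanoate | CC(C)C(=O)O[C@H]1CCC=C1C
F8 | step 1 | 2-methyl-2-[(1R)-2-methylcyclopent-2-en-1-yl]propanoic acid | OC(=O)C(C)(C)[C@@H]1CCC=C1C
F9 | step 1 | methyl 2-methyl-2-[(1R)-2-methylcyclopent-2-en-1-yl]propanoate | COC(=O)C(C)(C)[C@@H]1CCC=C1C
F10 | step 1 | methyl 2-[(1R)-3-hydroxy-2-methylcyclopentyl]-2-methylpropanoate (H and OH delivered anti to the side chain) | COC(=O)C(C)(C)[C@@H]1CC[C@@H](O)[C@@H]1C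
F11 | step 1 | methyl 2-methyl-2-[(1R)-2-methyl-3-oxocyclopentyl]propanoate (C2 epimers) | COC(=O)C(C)(C)[C@@H]1CCC(=O)C1C
F12 | step 6 | 2α,3α-bis{2-[bis(2,2,2-trifluoroethoxy)phosphoryl]propanoate} of 10 | CC(C(=O)O[C@@H]1[C@H](OC(=O)C(C)P(=O)(OCC(F)(F)F)OCC(F)(F)F)C[C@]2(C)CC(=O)CC[C@H]2C1(C)C)P(=O)(OCC(F)(F)F)OCC(F)(F)F
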